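**Retrosynthetic overview**
- The target is opened at the flavanone O1–C2 bond: an α‑aryl‑2'‑hydroxychalcone is closed by a catalytic enantioselective oxa‑Michael addition that sets C2 (R); C3 (S, trans) follows by equilibration.
- The 7''‑sulfate is carried through that ring closure as its neutral 2,2,2‑trichloroethyl (TCE) diester, put on the only non‑chelated OH of the open chalcone; the last step removes TCE, benzyl and ketal groups together.
- The chalcone comes from a Knoevenagel condensation of a deoxybenzoin with 4‑(benzyloxy)benzaldehyde.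
- The deoxybenzoin (C3–C8'' bond) comes from Pd α‑arylation of a protected phloroacetophenone with an 8‑iodoflavone.
- Ring order: the flavone rings are bought intact as luteolin (ketal, MOM, C8 iodination); the flavanone pyranone ring is the only ring formed, in step 9.

Assumption: the target is isolated as the free hydrogen sulfate as drawn (made from its ammonium salt on an acidic resin), and the dibenzyl ether of phloroacetophenone and 2,2,2‑trichloroethyl chlorosulfate are taken as catalogue compounds.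

**Route**

Step 1
Reactants: 1 luteolin; 2 dichlorodiphenylmethane
Product: 3 3',4'-O-(diphenylmethylene)luteolin
Conditions: Ph2CCl2 (1.5 equiv), Ph2O, 175 °C, 30 min
Reagents that add atoms: 2 dichlorodiphenylmethane, ClC(Cl)(c1ccccc1)c1ccccc1
Why: Catechol ketalisation with a gem‑dichloride forms the five‑membered diphenylmethylene ketal on the only vicinal diol and leaves the 5‑ and 7‑OH free.

Step 2
Reactants: 3 3',4'-O-(diphenylmethylene)luteolin; 4 chloromethyl methyl ether
Product: 5 5,7-bis-O-(methoxymethyl)-3',4'-O-(diphenylmethylene)luteolin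
Conditions: NaH (2.5 equiv), MOMCl (2.5 equiv), DMF, 0 °C → rt
Reagents that add atoms: 4 chloromethyl methyl ether, COCCl
Why: Williamson O‑alkylation under NaH caps both the acidic 7‑OH and the chelated 5‑OH, which is needed to steer the next substitution to C8.

Step 3
Reactants: 5 5,7-bis-O-(methoxymethyl)-3',4'-O-(diphenylmethylene)luteolin; 6 N-iodosuccinimide
Product: 7 8-iodo-5,7-bis-O-(methoxymethyl)-3',4'-O-(diphenylmethylene)luteolin
Conditions: NIS (1.1 equiv), DMF, rt, dark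
Reagents that add atoms: 6 N-iodosuccinimide, O=C1CCC(=O)N1I
Why: Electrophilic aromatic iodination of a 5,7‑dialkoxyflavone goes to C8 (between O1 and the 7‑alkoxy group), as established for 5,7‑dimethoxyflavones, and the neutral conditions spare the MOM ethers.

Step 4
Reactants: 8 1-[2,4-bis(benzyloxy)-6-hydroxyphenyl]ethanone; 4 chloromethyl methyl ether
Product: 9 1-[2,4-bis(benzyloxy)-6-(methoxymethoxy)phenyl]ethanone
Conditions: NaH (1.2 equiv), MOMCl (1.3 equiv), DMF, 0 °C → rt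
Reagents that add atoms: 4 chloromethyl methyl ether, COCCl
Why: Williamson etherification of the chelated phenol masks the future ring oxygen so that it cannot interfere with the Pd coupling or cyclise during the condensation.

Step 5
Reactants: 7 8-iodo-5,7-bis-O-(methoxymethyl)-3',4'-O-(diphenylmethylene)luteolin; 9 1-[2,4-bis(benzyloxy)-6-(methoxymethoxy)phenyl]ethanone
Product: 10 deoxybenzoin 8-{2-[2,4-bis(benzyloxy)-6-(methoxymethoxy)phenyl]-2-oxoethyl}-2-(2,2-diphenyl-1,3-benzodioxol-5-yl)-5,7-bis(methoxymethoxy)-4H-chromen-4-one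
Conditions: Pd2(dba)3 (2.5 mol%), XPhos (6 mol%), K3PO4 (2.5 equiv), 9 (1.3 equiv), toluene, 90 °C
Reagents that add atoms: none
Why: Pd‑catalysed ketone α‑arylation (Buchwald–Hartwig type) joins the methyl ketone enolate to the aryl iodide with a mild phosphate base the flavone tolerates, and the di‑ortho‑substituted product is too hindered to arylate twice.

Step 6
Reactants: 10 deoxybenzoin; 11 4-(benzyloxy)benzaldehyde
Product: 12 (E)-α-aryl chalcone 8-{(1E)-1-[2,4-bis(benzyloxy)-6-(methoxymethoxy)benzoyl]-2-[4-(benzyloxy)phenyl]ethenyl}-2-(2,2-diphenyl-1,3-benzodioxol-5-yl)-5,7-bis(methoxymethoxy)-4H-chromen-4-one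
Conditions: piperidine (0.3 equiv), AcOH (0.3 equiv), toluene, reflux, Dean–Stark
Reagents that add atoms: 11 4-(benzyloxy)benzaldehyde, O=Cc1ccc(OCc2ccccc2)cc1
Why: Knoevenagel‑type aldol condensation of the doubly activated methylene is driven by azeotropic water removal, and the MOM ether on O‑2' stops the reaction at the open chalcone (E isomer expected as the major one).

Step 7
Reactants: 12 (E)-α-aryl chalcone tris-MOM ether; 13 trimethylsilyl trifluoromethanesulfonate
Product: 15 chalcone triol 8-{(1E)-1-[2,4-bis(benzyloxy)-6-hydroxybenzoyl]-2-[4-(benzyloxy)phenyl]ethenyl}-2-(2,2-diphenyl-1,3-benzodioxol-5-yl)-5,7-dihydroxy-4H-chromen-4-one, via tris-TMS ether 14 (not isolated)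
Conditions: TMSOTf (6 equiv), 2,2'-bipyridyl (9 equiv), CH2Cl2, 0 °C → rt; then H2O, rt
Reagents that add atoms: 13 trimethylsilyl trifluoromethanesulfonate, C[Si](C)(C)OS(=O)(=O)C(F)(F)F (its Me3Si groups are present only in 14 and are lost again on hydrolysis)
Why: Non‑acidic MOM cleavage by the silyl triflate/2,2'‑bipyridyl method turns the three aryl MOM ethers into aryl TMS ethers that hydrolyse with water, so no free acid or base is present to trigger racemic ring closure or open the ketal.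

Step 8
Reactants: 15 chalcone triol; 16 2,2,2-trichloroethyl chlorosulfate
Product: 17 2-(2,2-diphenyl-1,3-benzodioxol-5-yl)-8-{(1E)-1-[2,4-bis(benzyloxy)-6-hydroxybenzoyl]-2-[4-(benzyloxy)phenyl]ethenyl}-5-hydroxy-4-oxo-4H-chromen-7-yl 2,2,2-trichloroethyl sulfate
Conditions: Cl3CCH2OSO2Cl (1.2 equiv), Et3N (1.5 equiv), DMAP (10 mol%), THF, −20 → 0 °C
Reagents that add atoms: 16 2,2,2-trichloroethyl chlorosulfate, ClS(=O)(=O)OCC(Cl)(Cl)Cl
Why: O‑sulfonylation (sulfuryl transfer from a chlorosulfate) takes place only at the non‑chelated, most acidic 7''‑OH, because the 2'‑OH and 5''‑OH are hydrogen‑bonded to their carbonyl groups; this also blocks O‑7'' as a competing nucleophile in the ring closure.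

Step 9
Reactants: 17 TCE-sulfated α-aryl-2'-hydroxychalcone
Product: 18 8-[(2R,3S)-5,7-bis(benzyloxy)-2-[4-(benzyloxy)phenyl]-4-oxo-3,4-dihydro-2H-chromen-3-yl]-2-(2,2-diphenyl-1,3-benzodioxol-5-yl)-5-hydroxy-4-oxo-4H-chromen-7-yl 2,2,2-trichloroethyl sulfate
Conditions: (R)-3,3'-bis(2,4,6-triisopropylphenyl)-BINOL N-triflylphosphoramide (10 mol%), 5 Å MS, toluene, −20 °C
Reagents that add atoms: none
Why: Proposed new method: a chiral N‑triflylphosphoramide‑catalysed enantioselective 6‑endo oxa‑Michael cyclisation of an unactivated α‑aryl‑2'‑hydroxychalcone, in which the acid protonates the enone carbonyl to give a p‑benzyloxybenzyl‑stabilised cation paired with the chiral anion while the anion's P=O/N–Tf site hydrogen‑bonds the 2'‑OH and delivers it to one face of Cβ to form the O1–C2 bond with 2R configuration, after which acid‑catalysed enol–keto equilibration places the C3 aryl trans (3S, diequatorial) without touching C2; the closest known reactions are the racemic acid‑catalysed chalcone–flavanone isomerisation, bifunctional thiourea‑catalysed oxa‑Michael closure of α‑alkoxycarbonyl chalcones, and N‑triflylphosphoramide‑catalysed Nazarov cyclisation with enantioselective protonation.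

Step 10
Reactants: 18 protected (2R,3S)-flavanone TCE sulfate
Product: 20 8-[(2R,3S)-5,7-dihydroxy-2-(4-hydroxyphenyl)-4-oxo-3,4-dihydro-2H-chromen-3-yl]-2-(3,4-dihydroxyphenyl)-5-hydroxy-4-oxo-4H-chromen-7-yl hydrogen sulfate (CNP0314990.1), via ammonium sulfate salt 19 (not isolated)
Conditions: 10% Pd/C, HCO2NH4 (12 equiv), THF/MeOH 1:1, rt → 40 °C; then Dowex 50W (H+), MeOH/H2O, 0 °C, lyophilise at once
Reagents that add atoms: none
Why: Catalytic transfer hydrogenolysis cleaves the three benzyl ethers and the diphenylmethylene ketal and reductively removes the trichloroethyl group from the sulfate diester (the known deprotection of TCE aryl sulfates) under near‑neutral conditions that leave C2 and C3 untouched, and cation exchange gives the hydrogen sulfate.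

**Compound list**

1 | luteolin, 2-(3,4-dihydroxyphenyl)-5,7-dihydroxy-4H-chromen-4-one | O=c1cc(-c2ccc(O)c(O)c2)oc2cc(O)cc(O)c12 | starting material
2 | dichlorodiphenylmethane | ClC(Cl)(c1ccccc1)c1ccccc1 | starting material
3 | 3',4'-O-(diphenylmethylene)luteolin, 2-(2,2-diphenyl-1,3-benzodioxol-5-yl)-5,7-dihydroxy-4H-chromen-4-one | O=c1cc(-c2ccc3c(c2)OC(c2ccccc2)(c2ccccc2)O3)oc2cc(O)cc(O)c12 | intermediate
4 | chloromethyl methyl ether (MOMCl) | COCCl | starting material
5 | 2-(2,2-diphenyl-1,3-benzodioxol-5-yl)-5,7-bis(methoxymethoxy)-4H-chromen-4-one | O=c1cc(-c2ccc3c(c2)OC(c2ccccc2)(c2ccccc2)O3)oc2cc(OCOC)cc(OCOC)c12 | intermediate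
6 | N-iodosuccinimide | O=C1CCC(=O)N1I | starting material
7 | 2-(2,2-diphenyl-1,3-benzodioxol-5-yl)-8-iodo-5,7-bis(methoxymethoxy)-4H-chromen-4-one | O=c1cc(-c2ccc3c(c2)OC(c2ccccc2)(c2ccccc2)O3)oc2c(I)c(OCOC)cc(OCOC)c12 | intermediate
8 | 1-[2,4-bis(benzyloxy)-6-hydroxyphenyl]ethanone | CC(=O)c1c(O)cc(OCc2ccccc2)cc1OCc1ccccc1 | starting material
9 | 1-[2,4-bis(benzyloxy)-6-(methoxymethoxy)phenyl]ethanone | CC(=O)c1c(OCOC)cc(OCc2ccccc2)cc1OCc1ccccc1 | intermediate
10 | deoxybenzoin, 8-{2-[2,4-bis(benzyloxy)-6-(methoxymethoxy)phenyl]-2-oxoethyl}-2-(2,2-diphenyl-1,3-benzodioxol-5-yl)-5,7-bis(methoxymethoxy)-4H-chromen-4-one | O=C(Cc1c(OCOC)cc(OCOC)c2c(=O)cc(-c3ccc4c(c3)OC(c3ccccc3)(c3ccccc3)O4)oc12)c1c(OCOC)cc(OCc2ccccc2)cc1OCc1ccccc1 | intermediate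
11 | 4-(benzyloxy)benzaldehyde | O=Cc1ccc(OCc2ccccc2)cc1 | starting material
12 | (E)-α-aryl chalcone tris-MOM ether, 8-{(1E)-1-[2,4-bis(benzyloxy)-6-(methoxymethoxy)benzoyl]-2-[4-(benzyloxy)phenyl]ethenyl}-2-(2,2-diphenyl-1,3-benzodioxol-5-yl)-5,7-bis(methoxymethoxy)-4H-chromen-4-one | O=C(c1c(OCOC)cc(OCc2ccccc2)cc1OCc1ccccc1)/C(=C/c1ccc(OCc2ccccc2)cc1)c1c(OCOC)cc(OCOC)c2c(=O)cc(-c3ccc4c(c3)OC(c3ccccc3)(c3ccccc3)O4)oc12 | intermediate
13 | trimethylsilyl trifluoromethanesulfonate | C[Si](C)(C)OS(=O)(=O)C(F)(F)F | starting material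
14 | tris(trimethylsilyl) ether of 15 (2'-, 5''- and 7''-OTMS; E alkene) | O=C(c1c(O[Si](C)(C)C)cc(OCc2ccccc2)cc1OCc1ccccc1)/C(=C/c1ccc(OCc2ccccc2)cc1)c1c(O[Si](C)(C)C)cc(O[Si](C)(C)C)c2c(=O)cc(-c3ccc4c(c3)OC(c3ccccc3)(c3ccccc3)O4)oc12 | intermediate
15 | chalcone triol, 8-{(1E)-1-[2,4-bis(benzyloxy)-6-hydroxybenzoyl]-2-[4-(benzyloxy)phenyl]ethenyl}-2-(2,2-diphenyl-1,3-benzodioxol-5-yl)-5,7-dihydroxy-4H-chromen-4-one | O=C(c1c(O)cc(OCc2ccccc2)cc1OCc1ccccc1)/C(=C/c1ccc(OCc2ccccc2)cc1)c1c(O)cc(O)c2c(=O)cc(-c3ccc4c(c3)OC(c3ccccc3)(c3ccccc3)O4)oc12 | intermediate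
16 | 2,2,2-trichloroethyl chlorosulfate | ClS(=O)(=O)OCC(Cl)(Cl)Cl | starting material
17 | 2-(2,2-diphenyl-1,3-benzodioxol-5-yl)-8-{(1E)-1-[2,4-bis(benzyloxy)-6-hydroxybenzoyl]-2-[4-(benzyloxy)phenyl]ethenyl}-5-hydroxy-4-oxo-4H-chromen-7-yl 2,2,2-trichloroethyl sulfate | O=C(c1c(O)cc(OCc2ccccc2)cc1OCc1ccccc1)/C(=C/c1ccc(OCc2ccccc2)cc1)c1c(OS(=O)(=O)OCC(Cl)(Cl)Cl)cc(O)c2c(=O)cc(-c3ccc4c(c3)OC(c3ccccc3)(c3ccccc3)O4)oc12 | intermediate
18 | 8-[(2R,3S)-5,7-bis(benzyloxy)-2-[4-(benzyloxy)phenyl]-4-oxo-3,4-dihydro-2H-chromen-3-yl]-2-(2,2-diphenyl-1,3-benzodioxol-5-yl)-5-hydroxy-4-oxo-4H-chromen-7-yl 2,2,2-trichloroethyl sulfate (2,3-trans) | O=C1c2c(OCc3ccccc3)cc(OCc3ccccc3)cc2O[C@@H](c2ccc(OCc3ccccc3)cc2)[C@@H]1c1c(OS(=O)(=O)OCC(Cl)(Cl)Cl)cc(O)c2c(=O)cc(-c3ccc4c(c3)OC(c3ccccc3)(c3ccccc3)O4)oc12 | intermediate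
19 | ammonium salt of the target sulfate, (2R,3S) | [NH4+].O=C1c2c(O)cc(O)cc2O[C@@H](c2ccc(O)cc2)[C@@H]1c1c(OS(=O)(=O)[O-])cc(O)c2c(=O)cc(-c3ccc(O)c(O)c3)oc12 | intermediate
20 | 8-[(2R,3S)-5,7-dihydroxy-2-(4-hydroxyphenyl)-4-oxo-3,4-dihydro-2H-chromen-3-yl]-2-(3,4-dihydroxyphenyl)-5-hydroxy-4-oxo-4H-chromen-7-yl hydrogen sulfate (CNP0314990.1) | O=C1c2c(O)cc(O)cc2O[C@@H](c2ccc(O)cc2)[C@@H]1c1c(OS(=O)(=O)O)cc(O)c2c(=O)cc(-c3ccc(O)c(O)c3)oc12 | target

**Step count and risks**

Total steps: 10. Longest linear sequence: 9 (steps 1, 2, 3, 5, 6, 7, 8, 9, 10 from luteolin); step 4 is the one‑step side branch.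

The three steps most likely to fail:

Step 5 (α‑arylation with a di‑ortho‑substituted aryl iodide; hydrodehalogenation or no coupling). The fallback sets out from 7 and 9 and comes back at 10, with the polarity of the coupling reversed. Miyaura borylation of 7 (B2pin2, PdCl2(dppf), KOAc, dioxane, 90 °C) gives the flavone 8‑pinacolboronate F1. Bromination of the kinetic enolate of 9 (LiHMDS, THF, −78 °C, then NBS) gives the α‑bromo ketone F2. A Suzuki–Miyaura sp2–sp3 coupling of F1 with F2 (PdCl2(dppf), K3PO4, THF/H2O, 60 °C), a known route to deoxybenzoins from phenacyl bromides, then gives 10.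

Step 6 (Knoevenagel condensation at a very crowded methylene; unfavourable equilibrium or amine attack on the flavone). The fallback sets out from 10 and comes back at 12 by a stepwise kinetic aldol and elimination. The lithium enolate of 10 (LiHMDS, THF, −78 °C) adds to 11 to give the β‑hydroxy ketone F3 as a diastereomer mixture. MsCl/Et3N (CH2Cl2, 0 °C) converts it into the mesylate F4, which is treated without isolation with DBU at rt to give 12 by E1cB elimination.

Step 9 (the proposed new cyclisation). Possible failures are low ee, the acid being tied up by the more basic flavone carbonyl, or induction in the wrong sense; the sense must be checked on the first run by ECD or X‑ray, and the (S)‑acid used if it is opposite. The fallback sets out from 17 and comes back at 18 using known chemistry. The classical acid‑catalysed chalcone–flavanone isomerisation with an achiral acid (MsOH 20 mol%, CH2Cl2, rt) gives the racemic trans flavanone, that is 18 together with its (2S,3R)‑enantiomer F5. Preparative chiral SFC on a polysaccharide phase separates them, and 18 goes on to step 10.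

**Further compounds**

F1 | step 5 | 2-(2,2-diphenyl-1,3-benzodioxol-5-yl)-5,7-bis(methoxymethoxy)-8-(4,4,5,5-tetramethyl-1,3,2-dioxaborolan-2-yl)-4H-chromen-4-one | O=c1cc(-c2ccc3c(c2)OC(c2ccccc2)(c2ccccc2)O3)oc2c(B3OC(C)(C)C(C)(C)O3)c(OCOC)cc(OCOC)c12
F2 | step 5 | 1-[2,4-bis(benzyloxy)-6-(methoxymethoxy)phenyl]-2-bromoethanone | O=C(CBr)c1c(OCOC)cc(OCc2ccccc2)cc1OCc1ccccc1
F3 | step 6 | β-hydroxy ketone (aldol adduct of 10 and 11, diastereomer mixture) | O=C(c1c(OCOC)cc(OCc2ccccc2)cc1OCc1ccccc1)C(C(O)c1ccc(OCc2ccccc2)cc1)c1c(OCOC)cc(OCOC)c2c(=O)cc(-c3ccc4c(c3)OC(c3ccccc3)(c3ccccc3)O4)oc12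
F4 | step 6 | mesylate of F3 (not isolated) | O=C(c1c(OCOC)cc(OCc2ccccc2)cc1OCc1ccccc1)C(C(OS(C)(=O)=O)c1ccc(OCc2ccccc2)cc1)c1c(OCOC)cc(OCOC)c2c(=O)cc(-c3ccc4c(c3)OC(c3ccccc3)(c3ccccc3)O4)oc12
F5 | step 9 | (2S,3R)-enantiomer of 18 (formed 1:1 with 18 in the racemic cyclisation) | O=C1c2c(OCc3ccccc3)cc(OCc3ccccc3)cc2O[C@H](c2ccc(OCc3ccccc3)cc2)[C@H]1c1c(OS(=O)(=O)OCC(Cl)(Cl)Cl)cc(O)c2c(=O)cc(-c3ccc4c(c3)OC(c3ccccc3)(c3ccccc3)O4)oc12
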